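I read each flask at 8.0 h, and what I want at that moment is the complex with one exchanged still standing in it.

    starting complex + incoming ligand ⇌ leaving ligand + complex with one exchanged (K1 = 0.27, k1 = 0.077 M⁻¹ min⁻¹)
    complex with one exchanged + incoming ligand ⇌ leaving ligand + complex with two exchanged (K2 = 22, k2 = 0.060 M⁻¹ min⁻¹)
    complex with two exchanged + incoming ligand ⇌ leaving ligand + complex with three exchanged (K3 = 0.030, k3 = 0.22 M⁻¹ min⁻¹)
    starting complex + complex with one exchanged → side product (k4 = 0.21 M⁻¹ min⁻¹)

| flask | starting complex | incoming ligand | leaving ligand | time |
|---|---|---|---|---|
| cedar | 0.021 M | 0.0100 M | 0.0210 M | 8.0 h |
| elm | 0.021 M | 0.0200 M | 0.0210 M | 8.0 h |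
| alder | 0.021 M | 0.0400 M | 0.0210 M | 8.0 h |
| ash | 0.021 M | 0.0800 M | 0.0210 M | 8.0 h |
| maple | 0.021 M | 0.150 M | 0.0210 M | 8.0 h |

1. amount of complex with one exchanged at the end, in percent of the starting complex charged for cedar, elm, alder, ash, maple, in this order
2. the shape of the row from first to last (falls all the way / rises all the way / falls, then rises / rises, then falls / hardly changes)

- percent here means starting complex units held: one side product counts as two
- "hardly changes" means that all values lie within two and a half points (for a concentration: within two and a half percent of the largest)
- run time (cedar): 8.0 h

In cedar that complex goes into side product with a half-life of 2.6 h, shorter than the run, so I let it keep pace with the starting complex beside it (the steady-state approximation). I carry one quantity, the hold: the amount of that complex over the starting complex present, which is its making (first forward constant times incoming ligand) over the sum of its ways out (back with leaving ligand, on with incoming ligand, into side product with starting complex). At cedar's charge the hold is 7.00 %. The row is then the hold times the starting complex left, and I solve that at both ends.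

In cedar the side reaction is faster than the second exchange, with half-lives of 2.6 h against 19 h, so I drain the starting complex by that route, two units per side product, second order. That leaves 77.1 %. By this reckoning leaving ligand gains 0.00240 M and incoming ligand loses as much; on those amounts the hold comes to 5.56 %, and cedar stands at 4.29 %.

In maple the second exchange is faster than the side reaction at the charge, so I take it as the drain instead. With incoming ligand at 0.129 M and leaving ligand at 0.0420 M for mid-run, the starting complex falls pseudo-first-order at the forward rate times the share going on rather than back. That leaves 15.4 %, and with two ligands exchanged per unit lost, maple stands at 5.73 %.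

The weak link is ash, where both routes run. Its hold at the charge is 40.5 %, and the side route by itself leaves 36.8 %, which gives 9.76 % at mid-run ligand amounts. Multiplying in the second exchange's drain lowers what is left to 22.4 % and the amount to 6.16 %. The first figure leaves out a drain and the second counts both at full strength, so I commit to their midpoint, 7.96 %, which stands above both ends. Its rise over cedar, 3.7 percentage points, is wider than the band of "hardly changes", so the shape I commit to is: rises, then falls.

The forecast gives 3.9 %, 6.4 %, 9 %, 9.8 % and 7 %, rises, then falls, on the ground that “more incoming ligand raises it at first”; its ash and maple stand above mine  and its cedar below.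

The flasks give 4.30 %, 7.04 %, 9.64 %, 9.86 % and 6.66 %: rises, then falls, with the turn read near 0.060 M of incoming ligand. In cedar half of the side reaction's turnover was done by 4.16 h, while the complex with one exchanged went from being made 1.47 times as fast as used at 2.25 h to 0.805 times at the end. In maple the starting complex fell from 25.2 % at 4.00 h to 13.0 %, while complex with two exchanged reached 52.6 %. The hold, 7.00 % at cedar's charge, comes to 5.05 % on cedar's end amounts, where the share reads 5.44 %; in ash the hold on the end amounts is 29.6 %, and the share reads 34.1 %.

The constants used here stand for no real mixture; the flask was simulated.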